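**Strategy.** Numbering along the target SMILES: chain C1–C5, C6 (bears C7H2OH), C8–C10, C11=C12, C13–C15, C16 (ester), C17, C18, C19, N20, C21. Ring A (C11=C12–C13–C14–C15) is made by one-carbon expansion of a cyclobutane (C12–C15) fused to ring B. Acid protonates the ring C alkene C10=C11 of this vinylcyclobutane; C15 migrates from C12 to C11 and loss of H11 leaves the tetrasubstituted C11=C12 bond, completing the 5-5-7 carbotricycle around C12, the carbon shared by rings A, B and C. The precursor, a cis-bicyclo[3.2.0]heptane fused to a cycloheptene, comes from a formal [3+2] cycloaddition onto a cyclobutene and ring-closing metathesis.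

Key step: step 10

Rings: A = C11, C12, C13, C14, C15; B = C12, C13, C16, C17, C18; C = C6, C8, C9, C10, C11, C12, C18; D = C6, C8, C21, N20, C19, C18. In this numbering the target is 3S, 6S, 8R, 13S, 16S, 18S.

Remark 1: compounds 1, 4, 17, 18 and all reagents are taken as commercially available.
Remark 2: the sense of induction of the amine catalyst in step 3 and of the sulfonamide ligand in step 22 is assumed from the usual models; the mirror-image catalyst would be used if the opposite sense is found.
Remark 3: C18 in compounds 5–14 is drawn as one epimer; the other would serve equally, because C18 is set anew in step 13.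

Step 1
Reactants: 1 methyl cyclobut-1-ene-1-carboxylate
Product: 2 (cyclobut-1-en-1-yl)methanol
Conditions: i-Bu2AlH (2.2 equiv), CH2Cl2, −78 to 0 °C
Reagents that add atoms: none
Why: Reduction of the conjugated ester with the aluminium hydride should proceed 1,2 to the allylic alcohol (ester reduction), with no stereocentre formed.

Step 2
Reactants: 2 (cyclobut-1-en-1-yl)methanol
Product: 3 cyclobut-1-ene-1-carbaldehyde
Conditions: MnO2, CH2Cl2, 23 °C; used as a solution
Reagents that add atoms: none
Why: Allylic alcohol oxidation with MnO2 should stop at the enal and leave the strained alkene untouched.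

Step 3
Reactants: 3 cyclobut-1-ene-1-carbaldehyde; 4 dimethyl 2-vinylcyclopropane-1,1-dicarboxylate
Product: 5 dimethyl 5-formyl-4-vinylbicyclo[3.2.0]heptane-2,2-dicarboxylate (cis-fused; formyl on C12, vinyl on C18, C13 as in the target)
Conditions: Pd2(dba)3 (3 mol%), PPh3 (12 mol%), (S)-2-[diphenyl(trimethylsilyloxy)methyl]pyrrolidine (20 mol%), PhCO2H (20 mol%), THF, 20 °C
Reagents that add atoms: none
Why: Proposed new method: the amine should condense with enal 3 to an iminium ion while zerovalent palladium opens 4 to a zwitterionic π-allyl palladium malonate; the malonate adds to C13 on the iminium face left open by the diphenyl(silyloxy)methyl group (this sets C13), the enamine then closes ring B on the π-allyl terminus from C12 so that the cyclobutane is necessarily cis-fused, and hydrolysis releases 5; the closest known reaction type is the synergistic palladium/secondary-amine formal [3+2] cycloaddition of vinylcyclopropane-1,1-diesters with β-substituted enals, extended here to an α,β-disubstituted cyclic enal whose ring strain should offset the α-branch.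

Step 4
Reactants: 5 dimethyl 5-formyl-4-vinylbicyclo[3.2.0]heptane-2,2-dicarboxylate
Product: 6 dimethyl 4-acetyl-5-formylbicyclo[3.2.0]heptane-2,2-dicarboxylate
Conditions: PdCl2 (10 mol%), CuCl (1 equiv), O2 (1 atm), DMF/H2O 7:1, 23 °C
Reagents that add atoms: water, O
Why: Tsuji–Wacker oxidation should convert the terminal vinyl group into the methyl ketone (C6=O, C8H3) with Markovnikov selectivity; C18 becomes epimerisable, which is of no consequence.

Step 5
Reactants: 6 dimethyl 4-acetyl-5-formylbicyclo[3.2.0]heptane-2,2-dicarboxylate
Product: 7 dimethyl 4-acetyl-5-vinylbicyclo[3.2.0]heptane-2,2-dicarboxylate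
Conditions: Ph3PCH3Br, KN(SiMe3)2 (1.05 equiv), THF, −78 to 0 °C
Reagents that add atoms: methylenetriphenylphosphorane, C=P(c1ccccc1)(c1ccccc1)c1ccccc1
Why: Wittig methylenation is much faster at the aldehyde than at the methyl ketone at low temperature and should give the 1-vinylcyclobutane (C11=C10) before any intramolecular aldol reaction of the keto aldehyde.

Step 6
Reactants: 7 dimethyl 4-acetyl-5-vinylbicyclo[3.2.0]heptane-2,2-dicarboxylate
Product: 8 dimethyl 4-(pent-4-enoyl)-5-vinylbicyclo[3.2.0]heptane-2,2-dicarboxylate
Conditions: LiN(i-Pr)2 (1.05 equiv), THF, −78 °C; allyl bromide, −78 to −20 °C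
Reagents that add atoms: allyl bromide, C=CCBr
Why: Kinetic deprotonation by the hindered amide base should occur at the methyl group (C8), and the enolate is C-allylated (enolate alkylation); the malonate has no acidic hydrogen.

Step 7
Reactants: 8 dimethyl 4-(pent-4-enoyl)-5-vinylbicyclo[3.2.0]heptane-2,2-dicarboxylate
Product: 9 tricyclic ketone: cyclohept-4-en-1-one ring C (C6=O, cis C10=C11) fused at C12–C18 to the bicyclo[3.2.0]heptane
Conditions: second-generation Grubbs catalyst (5 mol%), CH2Cl2, 40 °C
Reagents that add atoms: none
Why: Ring-closing metathesis of the two terminal alkenes should form seven-membered ring C with loss of ethylene; no stereocentre is formed.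

Step 8
Reactants: 9 tricyclic ketone
Product: 10 tricyclic C6 alcohol (both C6 epimers)
Conditions: NaBH4, MeOH, 0 °C
Reagents that add atoms: none
Why: NaBH4 should reduce the ketone and spare the malonate esters (chemoselective carbonyl reduction); the C6 carbinol centre is an inconsequential mixture because it is oxidised again in step 12.

Step 9
Reactants: 10 tricyclic C6 alcohol
Product: 11 tricyclic C6 trifluoroacetate (vinylcyclobutane, C10=C11)
Conditions: (CF3CO)2O, pyridine, CH2Cl2, 0 °C
Reagents that add atoms: trifluoroacetic anhydride, O=C(OC(=O)C(F)(F)F)C(F)(F)F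
Why: O-Acylation gives a non-participating, electron-withdrawing ester that should keep C6 from conjugating with, or trapping, the cations of step 10.

Step 10
Reactants: 11 tricyclic C6 trifluoroacetate
Product: 12 ring-expanded tricycle (rings A, B and C; C11=C12; C6 trifluoroacetate; gem-diester at C16)
Conditions: CF3SO3H (20 mol%), CH2Cl2, −40 to 0 °C
Reagents that add atoms: none
Why: Protonation of the cis alkene at C10 gives the secondary cation at C11, a cyclobutylcarbinyl cation; the C12–C15 bond, which should lie nearly perpendicular to the C9–C10–C11–C12 plane because ring C wraps around the outside of ring B, shifts from C12 to C11 with release of the cyclobutane strain, and the tertiary cation at C12 then loses H11 to give the tetrasubstituted alkene, so the step is overall an acid-catalysed isomerisation. The closest known reaction type is the acid-mediated cyclobutylcarbinyl-to-cyclopentyl Wagner–Meerwein ring expansion of alkenylcyclobutanes obtained from [2+2] photoadducts. Ring A is closed by a suprafacial 1,2-alkyl shift, that is by ring expansion by one carbon and not by an end-to-end cyclisation, and no other ring is made. No stereocentre is created: C13 keeps its bond to C14 and its configuration, and C12 becomes sp2. The step needs selectivity among three migrating bonds and three β-hydrogens: migration of C13 would give a bridgehead cation and migration of C18 a cyclobutyl cation, and loss of H13 or H18 should be disfavoured because C13 and C18 are bonded to carbons that carry electron-withdrawing groups (the gem-diester at C16, the trifluoroacetoxy group at C6), whereas H11 is flanked only by alkyl groups.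

Step 11
Reactants: 12 ring-expanded tricycle
Product: 13 tricyclic C6 alcohol with C11=C12
Conditions: K2CO3 (0.2 equiv), MeOH, 0 °C
Reagents that add atoms: none
Why: Trifluoroacetates undergo methanolysis under very mild base (transesterification), which should leave the methyl esters and the alkene untouched.

Step 12
Reactants: 13 tricyclic C6 alcohol
Product: 14 β,γ-unsaturated ketone (C6=O, C11=C12, H at C18)
Conditions: (n-Pr)4N[RuO4] (5 mol%), N-methylmorpholine N-oxide, 4 Å molecular sieves, CH2Cl2, 0 °C
Reagents that add atoms: none
Why: Neutral catalytic perruthenate oxidation of the secondary alcohol should give the β,γ-unsaturated ketone without moving the double bond into conjugation.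

Step 13
Reactants: 14 β,γ-unsaturated ketone
Product: 16 tetracyclic amino ketone (rings A–D; C6=O; gem-diester at C16), via C8-(methylaminomethyl) ketone 15 (not isolated)
Conditions: MeNH2 (40% aq., 1.1 equiv), CH2O (37% aq., 2.2 equiv), AcOH, MeOH, 55 °C
Reagents that add atoms: methylamine, CN; formaldehyde, C=O
Why: Double Mannich reaction: after aminomethylation at C8, the N-methylmethyleneiminium ion is attacked by C18 of the extended enol C6(OH)=C18–C12=C11 in a six-membered ring closure that forms ring D; the iminium should add to C18 from the convex face of the bowl-shaped diquinane (the face of H13, opposite the pseudo-axial ester on C16), which sets C18, and C8 is then fixed by the bridge.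

Step 14
Reactants: 17 3-(chloromethoxy)prop-1-ene; 18 triphenylphosphine
Product: 19 [(allyloxy)methyl]triphenylphosphonium chloride
Conditions: toluene, 23 °C
Reagents that add atoms: none
Why: SN2 quaternisation of the phosphine by the reactive α-chloro ether should give the phosphonium salt.

Step 15
Reactants: 16 tetracyclic amino ketone; 19 [(allyloxy)methyl]triphenylphosphonium chloride
Product: 21 allyl enol ether (C6=C7H–O–CH2CH=CH2), via allyloxymethylene ylide 20 (not isolated)
Conditions: KOtBu, THF, 0 to 50 °C
Reagents that add atoms: none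
Why: Wittig olefination with the alkoxymethylene ylide should convert the non-enolisable bridging ketone into the enol ether; its E/Z ratio is of no consequence.

Step 16
Reactants: 21 allyl enol ether
Product: 22 quaternary aldehyde (C6 bears C7HO and the allyl group C5–C4=C3)
Conditions: o-xylene, 180 °C, sealed tube
Reagents that add atoms: none
Why: Claisen rearrangement ([3,3]-sigmatropic) should deliver the allyl group to C6 from the less hindered face of the exocyclic enol ether, that of the three-atom aminomethylene bridge, which sets quaternary C6 with the formyl group over the cycloheptene.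

Step 17
Reactants: 22 quaternary aldehyde
Product: 23 primary alcohol (C7H2OH) with allyl group and gem-diester
Conditions: NaBH4, MeOH, 0 °C
Reagents that add atoms: none
Why: Chemoselective reduction of the neopentyl aldehyde by NaBH4 should leave the esters and both alkenes untouched.

Step 18
Reactants: 23 primary alcohol
Product: 24 monoester (C16–H and ester as in the target)
Conditions: LiCl, H2O, DMSO, 140 °C
Reagents that add atoms: none
Why: Krapcho dealkoxycarbonylation; the ester enolate left after loss of CO2 should be protonated at C16 from the convex face (anti to C14 and to the substituents on C6), which places the remaining ester cis to C14.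

Step 19
Reactants: 24 monoester
Product: 25 tert-butyldimethylsilyl ether of 24
Conditions: TBSCl, imidazole, DMF, 23 °C
Reagents that add atoms: tert-butyldimethylsilyl chloride, CC(C)(C)[Si](C)(C)Cl
Why: Silylation protects the C7 hydroxyl so that it cannot form a lactol with the C3 aldehyde made in step 21.

Step 20
Reactants: 25 silyl ether
Product: 27 C3 primary alcohol, via B-alkyl-9-BBN adduct 26 (not isolated)
Conditions: 9-BBN (2 equiv), THF, 23 °C; then Me3NO·2H2O, 60 °C
Reagents that add atoms: trimethylamine N-oxide, C[N+](C)(C)[O-]
Why: Hydroboration–oxidation: the bulky borane should add anti-Markovnikov to the terminal alkene only (the tetrasubstituted alkene is inert), and the amine oxide oxidises the C–B bond without oxidising the tertiary amine.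

Step 21
Reactants: 27 C3 primary alcohol
Product: 28 C3 aldehyde
Conditions: (n-Pr)4N[RuO4] (5 mol%), N-methylmorpholine N-oxide, 4 Å molecular sieves, CH2Cl2, 23 °C
Reagents that add atoms: none
Why: Catalytic perruthenate oxidation of the primary alcohol should stop at the aldehyde and tolerate the tertiary amine and the ester.

Step 22
Reactants: 28 C3 aldehyde
Product: 29 silyl ether of the target ((S)-carbinol at C3)
Conditions: Et2Zn (3 equiv), Ti(OiPr)4 (1.2 equiv), (1R,2R)-1,2-bis(trifluoromethanesulfonamido)cyclohexane (8 mol%), toluene, −20 °C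
Reagents that add atoms: diethylzinc, CC[Zn]CC
Why: Catalytic asymmetric addition of diethylzinc to the aldehyde; the chiral titanium bis(sulfonamide) catalyst should deliver ethyl to the Si face and so set C3 as S under reagent control.

Step 23
Reactants: 29 silyl ether of the target
Product: 30 CNP0291564.1
Conditions: HF·pyridine, THF, 0 to 23 °C
Reagents that add atoms: none
Why: Acidic fluoride desilylation of the primary silyl ether should release the C7 hydroxyl without epimerising C16.

**Compound list**

1 | methyl cyclobut-1-ene-1-carboxylate | COC(=O)C1=CCC1 | starting material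
2 | (cyclobut-1-en-1-yl)methanol | OCC1=CCC1 | intermediate
3 | cyclobut-1-ene-1-carbaldehyde | O=CC1=CCC1 | intermediate
4 | dimethyl 2-vinylcyclopropane-1,1-dicarboxylate (racemate) | COC(=O)C1(C(=O)OC)CC1C=C | starting material
5 | dimethyl 5-formyl-4-vinylbicyclo[3.2.0]heptane-2,2-dicarboxylate, cis-fused, vinyl and formyl cis | C=C[C@H]1CC(C(=O)OC)(C(=O)OC)[C@@H]2CC[C@]12C=O | intermediate
6 | dimethyl 4-acetyl-5-formylbicyclo[3.2.0]heptane-2,2-dicarboxylate | CC(=O)[C@H]1CC(C(=O)OC)(C(=O)OC)[C@@H]2CC[C@]12C=O | intermediate
7 | dimethyl 4-acetyl-5-vinylbicyclo[3.2.0]heptane-2,2-dicarboxylate | CC(=O)[C@H]1CC(C(=O)OC)(C(=O)OC)[C@@H]2CC[C@]12C=C | intermediate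
8 | dimethyl 4-(pent-4-enoyl)-5-vinylbicyclo[3.2.0]heptane-2,2-dicarboxylate | C=CCCC(=O)[C@H]1CC(C(=O)OC)(C(=O)OC)[C@@H]2CC[C@]12C=C | intermediate
9 | tricyclic ketone (cycloheptenone ring C fused to ring B and cyclobutane; C6=O, C10=C11) | O=C1CCC=C[C@]23CC[C@H]2C(C(=O)OC)(C(=O)OC)C[C@H]13 | intermediate
10 | C6 alcohol of 9 (both C6 epimers) | OC1CCC=C[C@]23CC[C@H]2C(C(=O)OC)(C(=O)OC)C[C@H]13 | intermediate
11 | C6 trifluoroacetate of 10 | O=C(OC1CCC=C[C@]23CC[C@H]2C(C(=O)OC)(C(=O)OC)C[C@H]13)C(F)(F)F | intermediate
12 | ring-expanded tricycle (rings A, B, C; C11=C12; C6 trifluoroacetate) | O=C(OC1CCCC2=C3[C@@H](CC2)C(C(=O)OC)(C(=O)OC)C[C@@H]31)C(F)(F)F | intermediate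
13 | C6 alcohol of 12 | OC1CCCC2=C3[C@@H](CC2)C(C(=O)OC)(C(=O)OC)C[C@@H]31 | intermediate
14 | β,γ-unsaturated ketone (C6=O, C11=C12, H at C18) | O=C1CCCC2=C3[C@@H](CC2)C(C(=O)OC)(C(=O)OC)C[C@@H]31 | intermediate
15 | C8-(methylaminomethyl) ketone, not isolated | O=C1C(CNC)CCC2=C3[C@@H](CC2)C(C(=O)OC)(C(=O)OC)C[C@@H]31 | intermediate
16 | tetracyclic amino ketone (rings A–D, C6=O, gem-diester at C16) | O=C1[C@H]2CCC3=C4[C@@H](CC3)C(C(=O)OC)(C(=O)OC)C[C@]41CN(C)C2 | intermediate
17 | 3-(chloromethoxy)prop-1-ene | C=CCOCCl | starting material
18 | triphenylphosphine | c1ccc(cc1)P(c1ccccc1)c1ccccc1 | starting material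
19 | [(allyloxy)methyl]triphenylphosphonium chloride | C=CCOC[P+](c1ccccc1)(c1ccccc1)c1ccccc1.[Cl-] | intermediate
20 | (allyloxy)methylenetriphenylphosphorane, not isolated | C=CCOC=P(c1ccccc1)(c1ccccc1)c1ccccc1 | intermediate
21 | allyl enol ether of 16 (C6=C7H–O–allyl, E/Z mixture) | C=CCOC=C1[C@H]2CCC3=C4[C@@H](CC3)C(C(=O)OC)(C(=O)OC)C[C@]41CN(C)C2 | intermediate
22 | quaternary aldehyde (C6: formyl and allyl) | C=CC[C@]1(C=O)[C@H]2CCC3=C4[C@@H](CC3)C(C(=O)OC)(C(=O)OC)C[C@]41CN(C)C2 | intermediate
23 | primary alcohol (C7H2OH), allyl, gem-diester | C=CC[C@]1(CO)[C@H]2CCC3=C4[C@@H](CC3)C(C(=O)OC)(C(=O)OC)C[C@]41CN(C)C2 | intermediate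
24 | monoester (C16 as in the target) | C=CC[C@]1(CO)[C@H]2CCC3=C4[C@@H](CC3)[C@@H](C(=O)OC)C[C@]41CN(C)C2 | intermediate
25 | tert-butyldimethylsilyl ether of 24 | C=CC[C@]1(CO[Si](C)(C)C(C)(C)C)[C@H]2CCC3=C4[C@@H](CC3)[C@@H](C(=O)OC)C[C@]41CN(C)C2 | intermediate
26 | B-alkyl-9-BBN adduct of 25, not isolated | B1(C2CCCC1CCC2)CCC[C@]1(CO[Si](C)(C)C(C)(C)C)[C@H]2CCC3=C4[C@@H](CC3)[C@@H](C(=O)OC)C[C@]41CN(C)C2 | intermediate
27 | C3 primary alcohol | OCCC[C@]1(CO[Si](C)(C)C(C)(C)C)[C@H]2CCC3=C4[C@@H](CC3)[C@@H](C(=O)OC)C[C@]41CN(C)C2 | intermediate
28 | C3 aldehyde | O=CCC[C@]1(CO[Si](C)(C)C(C)(C)C)[C@H]2CCC3=C4[C@@H](CC3)[C@@H](C(=O)OC)C[C@]41CN(C)C2 | intermediate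
29 | C7 tert-butyldimethylsilyl ether of the target | CC[C@H](O)CC[C@]1(CO[Si](C)(C)C(C)(C)C)[C@H]2CCC3=C4[C@@H](CC3)[C@@H](C(=O)OC)C[C@]41CN(C)C2 | intermediate
30 | CNP0291564.1 | CC[C@H](O)CC[C@]1(CO)[C@H]2CCC3=C4[C@@H](CC3)[C@@H](C(=O)OC)C[C@]41CN(C)C2 | target

**Step count.** Total: 23 steps. Longest linear sequence: 22 steps (steps 1–13 and 15–23; step 14 is a side branch).

**Steps most likely to fail**

Step 3 (Proposed new method). The α-branched enal may form its iminium ion slowly, so that uncatalysed, non-selective conjugate addition takes over, and closure of the hindered enamine on the π-allyl terminus may stall. The fallback sets out from 3 and comes back at 5. Dimethyl malonate is monoalkylated with (E)-1,4-diacetoxybut-2-ene under Pd(PPh3)4 to give dimethyl 2-[(E)-4-acetoxybut-2-en-1-yl]malonate F1. Its sodium salt adds in conjugate fashion to the strained acceptor 3 to give the trans-2-formylcyclobutyl malonate F2. Pd(PPh3)4 with pyrrolidine then closes ring B by intramolecular allylic alkylation of the aldehyde enamine, giving the racemic cycloadduct F3. Condensation with (1R,2R)-N,N'-dimethyl-1,2-diphenylethane-1,2-diamine gives two diastereomeric aminals; the one from the required enantiomer, aminal F4, is separated by chromatography and hydrolysed with dilute acid to 5.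

Step 10. The ring-expanded cation at C12 may lose H13 or H18 instead of H11, which would misplace the double bond and, through H13, erase the C13 stereocentre. The fallback sets out from 11 and comes back at 12. Allylic oxidation with SeO2 and t-BuOOH at C9, the only allylic CH2, gives the allylic alcohol F5. Catalytic acid then ionises it to the C9–C10–C11 allyl cation, the same shift of C15 follows, and loss of H11 is now driven by conjugation, giving the diene F6 (C9=C10–C11=C12). Diimide, generated from 2-nitrobenzenesulfonohydrazide and Et3N, reduces only the disubstituted C9=C10 alkene and returns 12.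

Step 13. The double bond may migrate into conjugation with the ketone before aminomethylation, and the iminium ion may add to the concave face of C18. The fallback sets out from 14 and comes back at 16. Deprotonation with LiN(i-Pr)2 at −78 °C removes the doubly activated H18 and gives the extended dienolate without prior isomerisation. α-Aminomethylation with N-benzyl-N-methylmethyleneiminium chloride gives the C18-aminomethyl ketone F7, whose diastereomers, if formed, can be separated at this stage. Hydrogenolysis (H2, Pd(OH)2 on carbon) removes the benzyl group to give the secondary amine F8 without reducing the tetrasubstituted alkene. Formaldehyde in acetic acid then closes ring D by intramolecular Mannich reaction at C8 to give 16.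

Further compounds
F1 | step 3 | dimethyl 2-[(E)-4-acetoxybut-2-en-1-yl]malonate | CC(=O)OC/C=C/CC(C(=O)OC)C(=O)OC
F2 | step 3 | dimethyl 2-[(E)-4-acetoxybut-2-en-1-yl]-2-(trans-2-formylcyclobutyl)malonate (racemate) | CC(=O)OC/C=C/CC(C(=O)OC)(C(=O)OC)C1CCC1C=O
F3 | step 3 | racemate of 5 | C=CC1CC(C(=O)OC)(C(=O)OC)C2CCC12C=O
F4 | step 3 | (4R,5R)-1,3-dimethyl-4,5-diphenylimidazolidine aminal of 5 | C=C[C@H]1CC(C(=O)OC)(C(=O)OC)[C@@H]2CC[C@]12C1N(C)[C@H](c2ccccc2)[C@@H](c2ccccc2)N1C
F5 | step 10 | C9 allylic alcohol of 11 (both C9 epimers) | O=C(OC1CC(O)C=C[C@]23CC[C@H]2C(C(=O)OC)(C(=O)OC)C[C@H]13)C(F)(F)F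
F6 | step 10 | ring-expanded diene (C9=C10, C11=C12; C6 trifluoroacetate) | O=C(OC1CC=CC2=C3[C@@H](CC2)C(C(=O)OC)(C(=O)OC)C[C@@H]31)C(F)(F)F
F7 | step 13 | C18-[(N-benzyl-N-methylamino)methyl] ketone | O=C1CCCC2=C3[C@@H](CC2)C(C(=O)OC)(C(=O)OC)C[C@]31CN(C)Cc1ccccc1
F8 | step 13 | C18-[(methylamino)methyl] ketone | O=C1CCCC2=C3[C@@H](CC2)C(C(=O)OC)(C(=O)OC)C[C@]31CNC
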